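The numbers of this flask were drawn at random within sensible limits; no experiment stands behind them.

Weigh the partner before starting: the catalytic cycle and the protic impurity both draw on it.

    substrate + free catalyst → catalyst intermediate A (k1 = 660 /M/min, Ea1 = 38.0 kJ/mol)
    partner + catalyst intermediate A → catalyst intermediate B (k2 = 42 /M/min, Ea2 = 59.0 kJ/mol)
    catalyst intermediate B → free catalyst + product (k3 = 60 /min, Ea3 = 73.0 kJ/mol)
    partner + product ⇌ idle adduct, settled at all times (K4 = 38 /M, ΔH4 = 2.00 kJ/mol)
    partner + protic impurity → quenched reagent (k5 = 0.33 /M/min, Ea5 = 57.0 kJ/mol)
    (constants at 25 °C)

| setting | violet | green | grey |
|---|---|---|---|
| substrate | 0.80 M | 0.80 M | 0.80 M |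
| partner | 1.10 equiv | 1.10 equiv | 1.10 equiv |
| protic impurity | 0.0400 M | 0.0400 M | 0.0400 M |
| free catalyst | 0.48 mol% | 0.48 mol% | 0.48 mol% |
| temperature | 25 °C | 33 °C | 41 °C |
| time | 6.0 h | 6.0 h | 6.0 h |

* which of these there is most of at the end, counted by the substrate in it, violet (catalyst intermediate B / substrate / product / catalyst intermediate A)
* which of these there is most of at the end, counted by the substrate in it, green (catalyst intermediate B / substrate / product / catalyst intermediate A)
* which of these there is most of at the end, counted by the substrate in it, grey (catalyst intermediate B / substrate / product / catalyst intermediate A)
* final amount of the leader among these, as a percentage of the substrate charged, in violet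
* final amount of the leader among these, as a percentage of the substrate charged, in green
* final amount of the leader among these, as a percentage of the substrate charged, in grey

- for product the idle adduct is counted in
- constants are those at 25 °C; use the activation energies and enthalpies for any other temperature

Two amounts carry the argument, both as fractions of the substrate charge: the substrate itself, and the partner left for it after the quench. With substrate and partner at their charges, the three steps of the cycle run at 528 /min, 37.0 /min and 60 /min, so at the very start catalyst intermediate A holds a share of 0.593 of the loading. Product then binds partner as idle adduct: with product near its charge, the second step runs below 1.18 /min, slower than the third step. Catalyst intermediate A is therefore taken as the resting state, with the whole loading placed in it as a simplification.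

Product and quench then both run in proportion to free partner, which cancels in their ratio, so idle adduct and the clock drop out of it. Per unit of conversion the impurity decays exponentially, with the exponent set by the quench constant divided by the second-step constant and by the catalyst fraction: the quench number 1.64. Activation energies of 57.0 kJ/mol and 59.0 kJ/mol lie close, so the same number is carried to green and grey as an approximation. At full conversion this reckons to a surviving fraction 0.195 of the impurity. From an impurity charge of 0.0500, the toll is 0.0403. The partner cover is 1.06, above the substrate. A share of catalyst intermediate A below one raises the exponent, but with the whole impurity charge quenched the cover is 1.05, still above the substrate. This reckoning gives a ceiling and no clock.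

The forecast names product, product and product as leaders, at 99.9%, 100% and 100%: “The impurity consumes about 0.034 M of partner”. The toll here differs slightly, at 0.0322 M.

Violet ends at >99.9% product, green at 100% and grey at 100%. In violet, 0.17% of the partner stands free at the end, while idle adduct holds 5.48% of the substrate charged. The outcome turns with a short charge: grey's neighbour with 0.280 equiv of partner has, at quench number 1.64, a cover of 0.262, below the substrate, and it ends with 26.2% product and 73.3% substrate.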